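Choose the charge for a ten-minute run by asking first what the flask must end in, and then how far it gets in that time.

all flasks: reagent 28.8 mM

| flask | substrate | partner | capture agent | remark | time |
|---|---|---|---|---|---|
| maple | 16 mM | 12.8 mM | 4.8 mM | run made earlier |  |
| birch | 32 mM | 12.8 mM | 4.8 mM | run made earlier |  |
| Monday's | 16 mM | 12.8 mM (fed, over 8.0 min) | 4.80 mM | all else is in the flask from the start; the feed brings no volume worth counting | 10 min |
| Friday's | 16 mM (fed, over 8.0 min) | 12.8 mM | 4.80 mM | all else is in the flask from the start; the feed brings no volume worth counting | 10 min |
| Saturday's | 16 mM | 12.8 mM | 4.80 mM | everything together at the start | 10 min |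

- maple (time / min: product / %): 0.500: 2.6; 1.50: 11.5; 3.00: 24.5; 4.00: 30.9; 6.00: 39.9
- birch (time / min: product / %): 0.250: 1.0; 0.417: 0.9; 0.833: 4.0; 1.50: 9.0; 3.00: 16.6

(scatter of a reading: 0.3 percentage points)

- the numbers in the tables scatter by 0.3 percentage points (one standard deviation)
- what may be going on: substrate + reagent -> open intermediate; reagent + partner -> second intermediate; open intermediate + second intermediate -> product; second intermediate + capture agent -> trapped intermediate

- the best flask by amount of product, in percent of the substrate charged; "all alike" if 1.5 percentage points covers them all (Monday's / Friday's / Saturday's / all alike)
- amount of product at the end, in percent of the substrate charged, Monday's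
- amount of product at the end, in percent of the substrate charged, Friday's
- amount of product at the end, in percent of the substrate charged, Saturday's

The proposed steps are these: substrate and reagent give open intermediate, reagent and partner give second intermediate, the two intermediates couple to product, and capture agent turns second intermediate into trapped intermediate.

Each product costs one partner and two of reagent, and partner is the limiting reagent for product, its 12.8 mM standing below the 16 mM of substrate and below the 14.4 mM of product that the reagent allows. Capture agent can take no more than its own 4.80 mM. Spare partner, S, is the charge of partner minus the charge of capture agent, 8.00 mM: second intermediate beyond capture's reach. Against the substrate that is 50.0 %, so with these charges product at the end state lies between this share and 80.0 %.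

One chemist holds the capture view: keep second intermediate scarce, feed the partner slowly, and choose Monday's, because up to 30.0 % of the substrate charged is at stake. The other holds the clock view: that stake is paid out at the end state, and the run stops at 10 min. The maple run, which is Saturday's recipe, gained 6.4 percentage points between 3.00 min and 4.00 min, then 9 points over the next 2.00 min. Its pace is falling. Holding that later pace to 10 min gives 57.9 %, so I put Saturday's lower, near 50.0 %. Monday's feed delivers its partner on average 4.00 min late, and I side with the clock.

The forecast names Saturday's, with 47 % for Monday's, 38 % for Friday's and 50 % for Saturday's, and says of Friday's “second intermediate forms early with little open intermediate”.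

The simulation gives Saturday's: Saturday's 49.1 %, Monday's 46.4 %, Friday's 35.4 %. Saturday's leads Monday's by 2.7 points, with the margin at 1.5 points.

    substrate + reagent → open intermediate (k = 0.820 M⁻¹ s⁻¹)
    reagent + partner → second intermediate (k = 14.0 M⁻¹ s⁻¹)
    open intermediate + second intermediate → product (k = 0.380 M⁻¹ s⁻¹)
    second intermediate + capture agent → trapped intermediate (k = 0.350 M⁻¹ s⁻¹)

The capture view has its region in a long wait: at 100 min Monday's holds 61.6 % of product, more than Saturday's 57.9 %. A neighbour of Saturday's charged with 4.0 mM of substrate turns the reckoning round. S stays the same and is now twice the substrate, so substrate, at 4.0 mM below the partner's 12.8 mM, becomes the limiting one, and at least 4.00 mM of second intermediate finds no open intermediate to meet at the end state. At 10.0 min that neighbour shows 76.6 % product and 0.199 % substrate, with 5.80 mM of second intermediate still standing.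

The data come from a simulation for substances that don't exist; noise was put on by code.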